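Both flavone units contain the same 2-aryl-4-pyranone, so the plan disconnects the O1–C2 bond of pyranone ring C (flavone 1: rings A, C, B) and the O1–C2 bond of pyranone ring E (flavone 2: rings D, E, F) together. One iodine–DMSO operation should close both rings of an ether-linked bis-chalcone and dehydrogenate them to C2=C3. The precursor already contains the hindered C8–O–C4 diaryl ether between rings A and F. Its ring A bears free hydroxyls at C2' and C4' and a benzyl ether at C6'; its ring D precursor is a symmetric 2',6'-dihydroxy-4'-methoxyphenyl ketone. The ether comes from fluoride displacement, the ring A enone from directed lithiation and Weinreb acylation.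

Key step: step 11

Assumption: both enone double bonds are carried as E (the thermodynamic aldol geometry); the target has no stereocentre, so no step has to set configuration.

Step 1
Reactants: 1 2,4,6-trihydroxybenzaldehyde
Product: 2 4-(benzyloxy)-2,6-dihydroxybenzaldehyde
Conditions: BnBr (1.05 equiv), CsHCO3 (1.5 equiv), MeCN, 60 °C
Reagents that add atoms: benzyl bromide, BrCc1ccccc1
Why: Williamson etherification under bicarbonate control, in which the 4-hydroxyl (para to the formyl group, most acidic, not held in the hydrogen bond to the carbonyl) should be alkylated before either ortho hydroxyl.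

Step 2
Reactants: 2 4-(benzyloxy)-2,6-dihydroxybenzaldehyde
Product: 3 4-(benzyloxy)-2,6-bis(methoxymethoxy)benzaldehyde
Conditions: NaH (2.5 equiv), MOMCl (2.5 equiv), DMF, 0 °C to rt
Reagents that add atoms: chloromethyl methyl ether, COCCl
Why: O-alkylation of the bis-phenoxide with MOMCl (Williamson type), NaH being strong enough to break the chelate to the formyl oxygen so that both ortho hydroxyls are capped.

Step 3
Reactants: 3 4-(benzyloxy)-2,6-bis(methoxymethoxy)benzaldehyde
Product: 5 4-(benzyloxy)-2,6-bis(methoxymethoxy)phenol, via aryl formate 4 (not isolated)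
Conditions: mCPBA (1.3 equiv), CH2Cl2, 0 °C to rt; then K2CO3 (cat.), MeOH, rt
Reagents that add atoms: mCPBA, O=C(OO)c1cccc(Cl)c1
Why: Baeyer–Villiger (Dakin-type) oxidation in which the electron-rich trialkoxyaryl group migrates in preference to hydrogen, and mild methanolysis of the formate then frees the phenol without touching the MOM or benzyl ethers.

Step 4
Reactants: 5 4-(benzyloxy)-2,6-bis(methoxymethoxy)phenol; 6 4-fluorobenzaldehyde
Product: 7 4-[4-(benzyloxy)-2,6-bis(methoxymethoxy)phenoxy]benzaldehyde
Conditions: K2CO3 (2 equiv), DMF, 110 °C, N2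
Reagents that add atoms: none
Why: Nucleophilic aromatic substitution (addition–elimination, SNAr), in which the para-formyl group activates fluoride toward the hindered 2,6-dioxygenated phenoxide, and the MOM and benzyl ethers are inert to carbonate.

Step 5
Reactants: 7 4-[4-(benzyloxy)-2,6-bis(methoxymethoxy)phenoxy]benzaldehyde
Product: 8 5-(benzyloxy)-2-[4-(dimethoxymethyl)phenoxy]-1,3-bis(methoxymethoxy)benzene
Conditions: HC(OMe)3 (3 equiv), PPTS (cat.), MeOH, rt; Et3N quench
Reagents that add atoms: trimethyl orthoformate, COC(OC)OC; methanol, CO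
Why: Acid-catalysed acetalisation with the orthoformate as water scavenger masks the aldehyde against butyllithium, and PPTS at room temperature is too weak to cleave aryl MOM ethers.

Step 6
Reactants: 9 (E)-4-methoxycinnamic acid
Product: 11 (E)-N-methoxy-3-(4-methoxyphenyl)-N-methylprop-2-enamide, via acid chloride 10 (not isolated)
Conditions: SOCl2, DMF (cat.), toluene, 70 °C; then MeNHOMe·HCl, K2CO3, CH2Cl2/H2O, 0 °C to rt
Reagents that add atoms: N,O-dimethylhydroxylamine hydrochloride, CNOC.Cl
Why: Acid chloride formation followed by Schotten–Baumann amidation gives the Weinreb amide, and the E double bond is not involved.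

Step 7
Reactants: 8 5-(benzyloxy)-2-[4-(dimethoxymethyl)phenoxy]-1,3-bis(methoxymethoxy)benzene; 11 (E)-N-methoxy-3-(4-methoxyphenyl)-N-methylprop-2-enamide
Product: 14 4-{4-(benzyloxy)-3-[(2E)-3-(4-methoxyphenyl)prop-2-enoyl]-2,6-bis(methoxymethoxy)phenoxy}benzaldehyde, via aryllithium 12 (not isolated), via acetal chalcone 13 (not isolated)
Conditions: n-BuLi (1.1 equiv), THF, −20 to 0 °C; then 11, −78 to 0 °C; then aq. HCl (0.5 M), THF, rt
Reagents that add atoms: water, O
Why: Directed ortho-metalation at one of the two equivalent ring A C–H positions (each flanked by OMOM and OBn, the most acidic sites) gives an aryllithium that adds once to the Weinreb amide through its chelated tetrahedral adduct (Weinreb ketone synthesis), and dilute acid then releases the E enone and hydrolyses the dimethyl acetal while the aryl MOM ethers should survive.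

Step 8
Reactants: 15 2',6'-dihydroxy-4'-methoxyacetophenone
Product: 16 2'-hydroxy-4'-methoxy-6'-(methoxymethoxy)acetophenone
Conditions: MOMCl (1.1 equiv), K2CO3, acetone, 0 °C to rt
Reagents that add atoms: chloromethyl methyl ether, COCCl
Why: Williamson-type alkylation of a symmetric ketone, where either hydroxyl may react and the remaining one is then held in a strong chelate to the carbonyl and resists a second alkylation at room temperature.

Step 9
Reactants: 14 4-{4-(benzyloxy)-3-[(2E)-3-(4-methoxyphenyl)prop-2-enoyl]-2,6-bis(methoxymethoxy)phenoxy}benzaldehyde; 16 2'-hydroxy-4'-methoxy-6'-(methoxymethoxy)acetophenone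
Product: 17 (2E)-1-[6-(benzyloxy)-3-{4-[(1E)-3-(2-hydroxy-4-methoxy-6-(methoxymethoxy)phenyl)-3-oxoprop-1-en-1-yl]phenoxy}-2,4-bis(methoxymethoxy)phenyl]-3-(4-methoxyphenyl)prop-2-en-1-one
Conditions: KOH (50% aq.), EtOH/THF, rt
Reagents that add atoms: none
Why: Claisen–Schmidt (crossed aldol) condensation in which the methyl ketone enolate adds to the non-enolisable aldehyde and E1cB dehydration gives the E enone, while the first chalcone has no enolisable hydrogen and its anisyl-substituted enone is a poor Michael acceptor.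

Step 10
Reactants: 17 (2E)-1-[6-(benzyloxy)-3-{4-[(1E)-3-(2-hydroxy-4-methoxy-6-(methoxymethoxy)phenyl)-3-oxoprop-1-en-1-yl]phenoxy}-2,4-bis(methoxymethoxy)phenyl]-3-(4-methoxyphenyl)prop-2-en-1-one
Product: 18 (2E)-1-[6-(benzyloxy)-3-{4-[(1E)-3-(2,6-dihydroxy-4-methoxyphenyl)-3-oxoprop-1-en-1-yl]phenoxy}-2,4-dihydroxyphenyl]-3-(4-methoxyphenyl)prop-2-en-1-one
Conditions: aq. HCl (3 M), MeOH/THF, 45 °C
Reagents that add atoms: none
Why: Acid-catalysed acetal hydrolysis removes all three MOM groups, while the benzyl ether and both enones should be stable to dilute HCl at this temperature.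

Step 11
Reactants: 18 (2E)-1-[6-(benzyloxy)-3-{4-[(1E)-3-(2,6-dihydroxy-4-methoxyphenyl)-3-oxoprop-1-en-1-yl]phenoxy}-2,4-dihydroxyphenyl]-3-(4-methoxyphenyl)prop-2-en-1-one
Product: 19 5-(benzyloxy)-7-hydroxy-8-[4-(5-hydroxy-7-methoxy-4-oxo-4H-chromen-2-yl)phenoxy]-2-(4-methoxyphenyl)-4H-chromen-4-one
Conditions: I2 (0.2 equiv), DMSO, 130 °C
Reagents that add atoms: none
Why: In each half the phenol oxygen ortho to the ketone adds to the enone β-carbon (oxa-Michael), the ketone is then iodinated at the α-carbon through its enol and loses HI to give C2=C3, and DMSO converts HI back to iodine, so iodine is needed only in catalytic amount. The closest known reaction is the iodine–DMSO oxidative cyclisation of a 2'-hydroxychalcone to a flavone, run here twice in one molecule. Ring C and ring E are each closed in the 6-endo-trig mode by forming their O1–C2 bond. No stereocentre is created, because C2 ends up sp2 in both rings. The step needs regiocontrol on ring A and 6-endo over 5-exo (aurone) closure: the C6' oxygen of ring A is benzylated, so only the C2' hydroxyl next to the aryloxy group can close and the ether lands at C8, the ring D precursor is symmetric so either hydroxyl gives the same 5-hydroxy-7-methoxy pattern, and iodine–DMSO is known to give flavones and not aurones. Catalytic iodine keeps HI low, which should protect the benzyl ether and limit iodination of the electron-rich rings.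

Step 12
Reactants: 19 5-(benzyloxy)-7-hydroxy-8-[4-(5-hydroxy-7-methoxy-4-oxo-4H-chromen-2-yl)phenoxy]-2-(4-methoxyphenyl)-4H-chromen-4-one
Product: 20 5,7-dihydroxy-8-[4-(5-hydroxy-7-methoxy-4-oxo-4H-chromen-2-yl)phenoxy]-2-(4-methoxyphenyl)-4H-chromen-4-one (CNP0124888.0)
Conditions: H2 (1 atm), 10% Pd/C, THF/MeOH, rt
Reagents that add atoms: none
Why: Hydrogenolysis of the single aryl benzyl ether over palladium on carbon, under which the diaryl ether, the two methyl ethers and the pyranone C2=C3 bonds should not be reduced.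

Compound list
1 | 2,4,6-trihydroxybenzaldehyde | O=Cc1c(O)cc(O)cc1O | starting material
2 | 4-(benzyloxy)-2,6-dihydroxybenzaldehyde | O=Cc1c(O)cc(OCc2ccccc2)cc1O | intermediate
3 | 4-(benzyloxy)-2,6-bis(methoxymethoxy)benzaldehyde | COCOc1cc(OCc2ccccc2)cc(OCOC)c1C=O | intermediate
4 | 4-(benzyloxy)-2,6-bis(methoxymethoxy)phenyl formate | COCOc1cc(OCc2ccccc2)cc(OCOC)c1OC=O | intermediate (not isolated)
5 | 4-(benzyloxy)-2,6-bis(methoxymethoxy)phenol | COCOc1cc(OCc2ccccc2)cc(OCOC)c1O | intermediate
6 | 4-fluorobenzaldehyde | O=Cc1ccc(F)cc1 | starting material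
7 | 4-[4-(benzyloxy)-2,6-bis(methoxymethoxy)phenoxy]benzaldehyde | COCOc1cc(OCc2ccccc2)cc(OCOC)c1Oc1ccc(C=O)cc1 | intermediate
8 | 5-(benzyloxy)-2-[4-(dimethoxymethyl)phenoxy]-1,3-bis(methoxymethoxy)benzene | COCOc1cc(OCc2ccccc2)cc(OCOC)c1Oc1ccc(C(OC)OC)cc1 | intermediate
9 | (E)-4-methoxycinnamic acid | COc1ccc(/C=C/C(=O)O)cc1 | starting material
10 | (E)-4-methoxycinnamoyl chloride | COc1ccc(/C=C/C(=O)Cl)cc1 | intermediate (not isolated)
11 | (E)-N-methoxy-3-(4-methoxyphenyl)-N-methylprop-2-enamide | COc1ccc(/C=C/C(=O)N(C)OC)cc1 | intermediate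
12 | {6-(benzyloxy)-3-[4-(dimethoxymethyl)phenoxy]-2,4-bis(methoxymethoxy)phenyl}lithium | COCOc1cc(OCc2ccccc2)c([Li])c(OCOC)c1Oc1ccc(C(OC)OC)cc1 | intermediate (not isolated)
13 | (2E)-1-{6-(benzyloxy)-3-[4-(dimethoxymethyl)phenoxy]-2,4-bis(methoxymethoxy)phenyl}-3-(4-methoxyphenyl)prop-2-en-1-one | COCOc1cc(OCc2ccccc2)c(C(=O)/C=C/c2ccc(OC)cc2)c(OCOC)c1Oc1ccc(C(OC)OC)cc1 | intermediate (not isolated)
14 | 4-{4-(benzyloxy)-3-[(2E)-3-(4-methoxyphenyl)prop-2-enoyl]-2,6-bis(methoxymethoxy)phenoxy}benzaldehyde | COCOc1cc(OCc2ccccc2)c(C(=O)/C=C/c2ccc(OC)cc2)c(OCOC)c1Oc1ccc(C=O)cc1 | intermediate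
15 | 2',6'-dihydroxy-4'-methoxyacetophenone | CC(=O)c1c(O)cc(OC)cc1O | starting material
16 | 2'-hydroxy-4'-methoxy-6'-(methoxymethoxy)acetophenone | CC(=O)c1c(O)cc(OC)cc1OCOC | intermediate
17 | (2E)-1-[6-(benzyloxy)-3-{4-[(1E)-3-(2-hydroxy-4-methoxy-6-(methoxymethoxy)phenyl)-3-oxoprop-1-en-1-yl]phenoxy}-2,4-bis(methoxymethoxy)phenyl]-3-(4-methoxyphenyl)prop-2-en-1-one | COCOc1cc(OCc2ccccc2)c(C(=O)/C=C/c2ccc(OC)cc2)c(OCOC)c1Oc1ccc(/C=C/C(=O)c2c(O)cc(OC)cc2OCOC)cc1 | intermediate
18 | (2E)-1-[6-(benzyloxy)-3-{4-[(1E)-3-(2,6-dihydroxy-4-methoxyphenyl)-3-oxoprop-1-en-1-yl]phenoxy}-2,4-dihydroxyphenyl]-3-(4-methoxyphenyl)prop-2-en-1-one | COc1ccc(/C=C/C(=O)c2c(OCc3ccccc3)cc(O)c(Oc3ccc(/C=C/C(=O)c4c(O)cc(OC)cc4O)cc3)c2O)cc1 | intermediate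
19 | 5-(benzyloxy)-7-hydroxy-8-[4-(5-hydroxy-7-methoxy-4-oxo-4H-chromen-2-yl)phenoxy]-2-(4-methoxyphenyl)-4H-chromen-4-one | COc1ccc(-c2cc(=O)c3c(OCc4ccccc4)cc(O)c(Oc4ccc(-c5cc(=O)c6c(O)cc(OC)cc6o5)cc4)c3o2)cc1 | intermediate
20 | 5,7-dihydroxy-8-[4-(5-hydroxy-7-methoxy-4-oxo-4H-chromen-2-yl)phenoxy]-2-(4-methoxyphenyl)-4H-chromen-4-one | COc1ccc(-c2cc(=O)c3c(O)cc(O)c(Oc4ccc(-c5cc(=O)c6c(O)cc(OC)cc6o5)cc4)c3o2)cc1 | target

Total step count: 12. Longest linear sequence: 10 steps (steps 1–5, 7 and 9–12, from compound 1); steps 6 and 8 are one-step side branches.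

Steps most likely to fail

Step 11. The second ring closure may stall at a half-cyclised stage, the electron-rich rings may be iodinated, or the benzyl ether may be lost before ring A has closed, which would open the way to the 6-aryloxy isomer. The fallback sets out from 18 and separates ring closure from oxidation. NaOAc in refluxing EtOH should effect the double oxa-Michael closure, with no oxidant present, to the bis-flavanone 5-(benzyloxy)-7-hydroxy-8-[4-(5-hydroxy-7-methoxy-4-oxochroman-2-yl)phenoxy]-2-(4-methoxyphenyl)chroman-4-one F1, a mixture of diastereomers. Dehydrogenation of both C2–C3 bonds with DDQ in refluxing dioxane would then remove the two stereocentres and return to the route at 19.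

Step 7. Lithiation may occur at the wrong place (the benzylic methylene of the benzyl ether followed by Wittig rearrangement, or ring F next to the acetal), and the amide may suffer conjugate or double addition. The fallback sets out from 8 and fixes the metalation site by halogen. NBS in MeCN at 0 °C should brominate the only strongly activated ring position to give 1-(benzyloxy)-2-bromo-4-[4-(dimethoxymethyl)phenoxy]-3,5-bis(methoxymethoxy)benzene F2. Bromine–lithium exchange with n-BuLi in THF at −78 °C then generates aryllithium 12 site-specifically, below the temperature at which benzylic deprotonation competes. Addition of 11 and the same dilute acid work-up return to the route at 14.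

Step 1. Alkylation may run on to the ortho hydroxyls or start there, giving mixtures of mono- and dibenzyl ethers that are hard to separate. The fallback sets out from 1 and replaces selective protection by selective deprotection. Excess BnBr with K2CO3 in DMF gives 2,4,6-tris(benzyloxy)benzaldehyde F3. MgBr2·OEt2 in refluxing toluene/Et2O should then cleave only the two benzyl ethers ortho to the formyl group through chelation to its oxygen, leaving the para ether and returning to the route at 2.

Further compounds
F1 | step 11 | 5-(benzyloxy)-7-hydroxy-8-[4-(5-hydroxy-7-methoxy-4-oxochroman-2-yl)phenoxy]-2-(4-methoxyphenyl)chroman-4-one (mixture of diastereomers) | COc1ccc(C2CC(=O)c3c(OCc4ccccc4)cc(O)c(Oc4ccc(C5CC(=O)c6c(O)cc(OC)cc6O5)cc4)c3O2)cc1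
F2 | step 7 | 1-(benzyloxy)-2-bromo-4-[4-(dimethoxymethyl)phenoxy]-3,5-bis(methoxymethoxy)benzene | COCOc1cc(OCc2ccccc2)c(Br)c(OCOC)c1Oc1ccc(C(OC)OC)cc1
F3 | step 1 | 2,4,6-tris(benzyloxy)benzaldehyde | O=Cc1c(OCc2ccccc2)cc(OCc2ccccc2)cc1OCc1ccccc1
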